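## The problem

The target is a biflavanone. Its eriodictyol half (ring A = phloroglucinol ring, ring C = pyranone with O1, C2, C3, C4, ring B = catechol; atoms unprimed) is bonded through C3 to C8'' of a naringenin half (ring D = phloroglucinol ring, ring F = pyranone, ring E = 4-hydroxyphenyl; atoms double-primed). The single inter-unit bond C3–C8'' is the hardest connection: it is flanked by C2 (bearing ring B) and the C4 carbonyl on one side and by O1'' and the 7''-oxygen on the other, so at the sp3 level it means arylating a secondary, enolisable carbon with a doubly ortho-substituted arene. There are three stereocentres, C2 and C3 in ring C and C2'' in ring F. The SMILES encodes 2R,3R,2''R; with the priorities C4 > C2 > C8'' > H at C3 and O1 > C1' > C3 > H at C2 this is the cis isomer, with ring B and ring D on the same face of ring C. The cis arrangement is the less stable one: C3–H is α to the C4 ketone and carries an aryl group, so base or prolonged acid would epimerise it to trans, and both C2 centres are lost by retro-oxa-Michael opening to 2'-hydroxychalcones. C2'' lies beyond the C3–C8'' axis and cannot be controlled from C2/C3, so it needs reagent control of its own, or the same reagent. Seven phenols (two chelated to carbonyl groups, two forming an oxidisable catechol) must be unmasked at the end without base. The feature the route uses: H-2 and H-3 are cis and C2 and C2'' have the same sense, so all three centres are what results when H2 adds syn to the same face of the C2=C3 bond of ring C and of the C2''=C3'' bond of ring F in the flat, stereocentre-free 3,8''-biflavone.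

## Retrosynthesis

**12 to 11.** The seven O–CH2Ph bonds of the hepta-O-benzyl ether 11 are cut. Benzyl is preferred to methyl (removal needs BBr3) or acyl (removal needs base) because hydrogenolysis is neutral and leaves the cis C3–H and both C2 centres alone. The forward reaction must cleave seven ethers without touching two ketones and two cyclic benzylic C–O bonds.

**11 to 9.** Four C–H bonds are removed (C2–H, C3–H, C2''–H, C3''–H), which leads back to the hepta-O-benzyl biflavone 9. Against the neighbouring choice of setting the centres on each half before joining them, this cut removes all three stereocentres at once and removes every base-labile element from the run-up. It also turns the C3–C8'' bond into an sp2–sp2 bond. Compound 9 has no stereocentre and is a robust flavone. The forward reaction must add H2 syn to both pyranone C=C bonds from the same face, chemoselectively; the ring F bond is an ordinary flavone, the ring C bond is tetrasubstituted and is the uncertain part.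

**9 to 4 and 8.** The C3–C8'' bond is cut to the 3-iodoflavone 4 and the 8-boronate 8. The polarity follows the natural reactivity of each half: C3 of a flavone can be metalated and iodinated, while C8 of a 5,7-dialkoxyflavone is where electrophilic iodine enters, so a halide at C8 can be turned into boron. Building ring C around a preformed aryl–CH2 bond (deoxybenzoin logic) would be longer. Both fragments are flavones two or three steps from commercial natural products. The forward reaction is a cross-coupling between two doubly flanked sp2 carbons.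

**4 to 2 to 1.** The C3–I bond is cut to tetra-O-benzylluteolin 2 (deprotonative iodination), and the four O–benzyl bonds are cut to luteolin 1. Lithiation is chosen over electrophilic iodination because ring A of 2 is more nucleophilic than C3.

**8 to 7 to 6 to 5.** The C–B bond is cut to the 8-iodide 7, the C8–I bond to tri-O-benzylapigenin 6, and the three O–benzyl bonds to apigenin 5. The forward iodination must select C8 over C6, which the 5-O-alkyl group is expected to secure.

## Roads not taken

**Alternative 1:** Cut C3–C8'' between two finished, separately made flavanones. The forward key step would be a palladium-catalysed α-arylation of the enolate of (2R)-tetra-O-benzyleriodictyol A1 with (2R)-8-bromo-tri-O-benzylnaringenin A2. This is the route most chemists would draw first.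
- The enolate of A1 expels its ring phenoxide (retro-oxa-Michael), which erases C2.
- The arylpalladium species from A2 is doubly ortho-substituted and must meet a secondary enolate carbon next to ring B.
- Whatever couples is formed under basic, equilibrating conditions and ends as the trans isomer A3, not the cis target.
- Each half needs its own asymmetric synthesis before the coupling, so the route is longer.

The chosen plan makes the same bond between two sp2 carbons and sets the stereocentres afterwards.

**Alternative 2:** Cut ring C at O1–C2 and C2–C3 (the 2-aryl-isoflavanone logic). The forward key step would be an amine-mediated Knoevenagel condensation and oxa-Michael closure of the deoxybenzoin A4 with 3,4-bis(benzyloxy)benzaldehyde A5.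
- The C3–C8'' bond is then made early at a CH2 group, which is an advantage.
- The ring closure is reversible and gives the trans-2,3-diarylchromanone A6, racemic at C2/C3.
- The cis arrangement would need a separate kinetic epimerisation, and the absolute configuration a separation against C2''.
- A4 itself costs an α-arylation plus protecting-group work.

The sequence is longer and controls none of the three centres directly.

**Alternative 3:** Cut both C–C bonds at C3 (C3–C8'' and C2–C3) and O1–C2. The forward key step would be a Hooz-type three-component coupling of the B-aryl-9-borabicyclononane A7 (from 7), the diazoketone A8 and the aldehyde A5. Migration of ring D from boron to the diazo carbon gives a boron enolate that adds to the aldehyde. The anti aldol A9 would then be closed to ring C by a Mitsunobu etherification with inversion at C2, which gives the cis relationship.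
- Three components meet at C3, which is attractive.
- Absolute control would need a chiral, non-migrating boron ligand, and the migration of so hindered an aryl group is not secured.
- A9 is prone to retro-aldol cleavage and dehydration while its phenol is unmasked.
- C2'' would still need its own asymmetric step.

That is two uncertain steps instead of one and roughly twice the step count.

Key step: step 7

Assumption: the SMILES is read as (2R,3R,2''R) with H-2 and H-3 cis; the C3–C8'' axis carries no descriptor and is taken to rotate freely enough in 11 and 12 that rotamers converge.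

## Route

Step 1
Reactants: 1 luteolin (2-(3,4-dihydroxyphenyl)-5,7-dihydroxy-4H-chromen-4-one)
Product: 2 5,7-bis(benzyloxy)-2-[3,4-bis(benzyloxy)phenyl]-4H-chromen-4-one
Conditions: BnBr (6 equiv), K2CO3 (6 equiv), DMF, 80 °C
Reagents that add atoms: benzyl bromide, BrCc1ccccc1
Why: Williamson ether synthesis on all four phenols; heat and excess reagent are needed for the 5-OH, which is hydrogen-bonded to the C4 carbonyl. Benzyl is chosen because it can leave at the end by neutral hydrogenolysis.

Step 2
Reactants: 2 5,7-bis(benzyloxy)-2-[3,4-bis(benzyloxy)phenyl]-4H-chromen-4-one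
Product: 4 5,7-bis(benzyloxy)-2-[3,4-bis(benzyloxy)phenyl]-3-iodo-4H-chromen-4-one, via 3-lithioflavone 3 (not isolated)
Conditions: LiN(iPr)2 (1.5 equiv), THF, −78 °C; then I2, −78 °C to 0 °C
Reagents that add atoms: iodine, II
Why: Deprotonative lithiation of the flavone C3–H, the vinylic C–H next to the carbonyl group that holds the lithium, followed by an iodine quench. The regiochemistry is fixed by the site of metalation and not by the nucleophilicity of ring A, which an electrophilic iodination would attack first.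

Step 3
Reactants: 5 apigenin (5,7-dihydroxy-2-(4-hydroxyphenyl)-4H-chromen-4-one)
Product: 6 5,7-bis(benzyloxy)-2-[4-(benzyloxy)phenyl]-4H-chromen-4-one
Conditions: BnBr (5 equiv), K2CO3 (5 equiv), DMF, 80 °C
Reagents that add atoms: benzyl bromide, BrCc1ccccc1
Why: Williamson ether synthesis as in step 1; the 5-O-benzyl group also steers the iodination of step 4 to C8.

Step 4
Reactants: 6 5,7-bis(benzyloxy)-2-[4-(benzyloxy)phenyl]-4H-chromen-4-one
Product: 7 5,7-bis(benzyloxy)-2-[4-(benzyloxy)phenyl]-8-iodo-4H-chromen-4-one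
Conditions: NIS (1.1 equiv), CF3CO2H (cat.), MeCN, 0 °C to rt
Reagents that add atoms: N-iodosuccinimide, O=C1CCC(=O)N1I
Why: Electrophilic aromatic iodination; in 5-O-alkylated 5,7-dioxygenated flavones ring A reacts at C8 (C6 reacts first only when the 5-OH is free and chelated). Ring E and C3 are much less nucleophilic.

Step 5
Reactants: 7 5,7-bis(benzyloxy)-2-[4-(benzyloxy)phenyl]-8-iodo-4H-chromen-4-one
Product: 8 5,7-bis(benzyloxy)-2-[4-(benzyloxy)phenyl]-8-(4,4,5,5-tetramethyl-1,3,2-dioxaborolan-2-yl)-4H-chromen-4-one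
Conditions: B2pin2 (1.5 equiv), PdCl2(dppf) (5 mol %), KOAc, 1,4-dioxane, 90 °C
Reagents that add atoms: bis(pinacolato)diboron, CC1(C)OB(OC1(C)C)B1OC(C)(C)C(C)(C)O1
Why: Miyaura borylation of an aryl iodide. The pinacol ester is preferred to the free boronic acid because a di-ortho-oxygenated arylboron species protodeboronates easily.

Step 6
Reactants: 4 5,7-bis(benzyloxy)-2-[3,4-bis(benzyloxy)phenyl]-3-iodo-4H-chromen-4-one; 8 5,7-bis(benzyloxy)-2-[4-(benzyloxy)phenyl]-8-(4,4,5,5-tetramethyl-1,3,2-dioxaborolan-2-yl)-4H-chromen-4-one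
Product: 9 5,7-bis(benzyloxy)-2-[3,4-bis(benzyloxy)phenyl]-3-{5,7-bis(benzyloxy)-2-[4-(benzyloxy)phenyl]-4-oxo-4H-chromen-8-yl}-4H-chromen-4-one
Conditions: Pd(OAc)2 (10 mol %), SPhos (20 mol %), K3PO4, toluene/H2O (10:1), 100 °C
Reagents that add atoms: none
Why: Suzuki–Miyaura coupling of an α-iodo enone with an arylboronate; a bulky dialkylbiarylphosphine is used because both coupling carbons are flanked by two substituents. The product has no stereocentre and its C3–C8'' bond joins two sp2 carbons.

Step 7
Reactants: 9 5,7-bis(benzyloxy)-2-[3,4-bis(benzyloxy)phenyl]-3-{5,7-bis(benzyloxy)-2-[4-(benzyloxy)phenyl]-4-oxo-4H-chromen-8-yl}-4H-chromen-4-one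
Product: 11 (2R,3R)-5,7-bis(benzyloxy)-2-[3,4-bis(benzyloxy)phenyl]-3-{(2R)-5,7-bis(benzyloxy)-2-[4-(benzyloxy)phenyl]-4-oxochroman-8-yl}chroman-4-one, via half-reduced flavanone–flavone 10 (not isolated)
Conditions: Ru(cod)(2-methylallyl)2 (10 mol %), SINpEt·HBF4 (20 mol %; the ligand antipode that gives 2R-flavanones), KOtBu (18 mol %), H2 (100 bar), toluene/n-hexane, 40 °C
Reagents that add atoms: none
Why: Proposed new method: the closest known reaction is the asymmetric hydrogenation of flavones (2-arylchromones) to flavanones with chiral N-heterocyclic-carbene ruthenium catalysts (SINpEt·HBF4 is 1,3-bis[1-(naphthalen-1-yl)ethyl]-4,5-dihydroimidazolium tetrafluoroborate); here it is asked to act twice in one molecule, on the ordinary trisubstituted C2''=C3'' bond of ring F and on the tetrasubstituted C2=C3 bond of ring C. Mechanistically the ruthenium hydride transfers hydride to the electrophilic C2 terminus of the vinylogous ester and the resulting ruthenium enolate takes up the second hydrogen at C3 from the same face, so each pyranone receives H2 syn; ring F should react first to give 10 and ring C then follows. No ring is closed. C2'' and C2 are set by the chiral ligand, which meets the same local element in both halves (a 5,7-bis(benzyloxy)benzopyranone with an aryl group on C2) and should therefore deliver hydrogen to the same face of both rings, the face on which O1, C2, C3 (and O1'', C2'', C3'') run counterclockwise, as the R descriptor at both centres demands; the ligand antipode is fixed beforehand on 6 as a model. C3 is set relative to C2 by the syn course of the addition, and if the second hydrogen instead arrived as a proton on a free enolate it would still enter anti to ring B and give the same cis isomer. The step needs selectivity for C=C over C=O, over the benzyl ethers and over the benzenoid rings, and no epimerisation at C3: both carbonyl groups are deactivated by the 5- and 7-benzyloxy donors, this catalyst type leaves benzyl ethers and carbocyclic arenes alone, and the alkoxide is kept below the amount of azolium salt so that no free base meets the product. The tetrasubstituted bond of ring C is the uncertain part, because ring D stands perpendicular to it and its two ortho substituents cover both faces of C3, which is why the step is argued from hydride attack at the more open C2 and not from olefin coordination.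

Step 8
Reactants: 11 (2R,3R)-5,7-bis(benzyloxy)-2-[3,4-bis(benzyloxy)phenyl]-3-{(2R)-5,7-bis(benzyloxy)-2-[4-(benzyloxy)phenyl]-4-oxochroman-8-yl}chroman-4-one
Product: 12 (2R,3R)-2-(3,4-dihydroxyphenyl)-5,7-dihydroxy-3-[(2R)-5,7-dihydroxy-2-(4-hydroxyphenyl)-4-oxochroman-8-yl]chroman-4-one
Conditions: H2 (1 atm), Pd(OH)2/C, EtOAc/MeOH (1:1), rt
Reagents that add atoms: none
Why: Hydrogenolysis of seven aryl benzyl ethers under neutral conditions; no base or Lewis acid meets the cis-configured C3–H or the two C2 centres. The chromanone carbonyl groups and the cyclic benzylic C–O bonds should be retained when the reaction is stopped at full debenzylation.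

## Compound list

1 | luteolin, 2-(3,4-dihydroxyphenyl)-5,7-dihydroxy-4H-chromen-4-one | O=c1cc(-c2ccc(O)c(O)c2)oc2cc(O)cc(O)c12 | starting material
2 | 5,7-bis(benzyloxy)-2-[3,4-bis(benzyloxy)phenyl]-4H-chromen-4-one | O=c1cc(-c2ccc(OCc3ccccc3)c(OCc3ccccc3)c2)oc2cc(OCc3ccccc3)cc(OCc3ccccc3)c12 | intermediate
3 | 5,7-bis(benzyloxy)-2-[3,4-bis(benzyloxy)phenyl]-3-lithio-4H-chromen-4-one (not isolated) | [Li]c1c(-c2ccc(OCc3ccccc3)c(OCc3ccccc3)c2)oc2cc(OCc3ccccc3)cc(OCc3ccccc3)c2c1=O | intermediate
4 | 5,7-bis(benzyloxy)-2-[3,4-bis(benzyloxy)phenyl]-3-iodo-4H-chromen-4-one | O=c1c(I)c(-c2ccc(OCc3ccccc3)c(OCc3ccccc3)c2)oc2cc(OCc3ccccc3)cc(OCc3ccccc3)c12 | intermediate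
5 | apigenin, 5,7-dihydroxy-2-(4-hydroxyphenyl)-4H-chromen-4-one | O=c1cc(-c2ccc(O)cc2)oc2cc(O)cc(O)c12 | starting material
6 | 5,7-bis(benzyloxy)-2-[4-(benzyloxy)phenyl]-4H-chromen-4-one | O=c1cc(-c2ccc(OCc3ccccc3)cc2)oc2cc(OCc3ccccc3)cc(OCc3ccccc3)c12 | intermediate
7 | 5,7-bis(benzyloxy)-2-[4-(benzyloxy)phenyl]-8-iodo-4H-chromen-4-one | O=c1cc(-c2ccc(OCc3ccccc3)cc2)oc2c(I)c(OCc3ccccc3)cc(OCc3ccccc3)c12 | intermediate
8 | 5,7-bis(benzyloxy)-2-[4-(benzyloxy)phenyl]-8-(4,4,5,5-tetramethyl-1,3,2-dioxaborolan-2-yl)-4H-chromen-4-one | O=c1cc(-c2ccc(OCc3ccccc3)cc2)oc2c(B3OC(C)(C)C(C)(C)O3)c(OCc3ccccc3)cc(OCc3ccccc3)c12 | intermediate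
9 | 5,7-bis(benzyloxy)-2-[3,4-bis(benzyloxy)phenyl]-3-{5,7-bis(benzyloxy)-2-[4-(benzyloxy)phenyl]-4-oxo-4H-chromen-8-yl}-4H-chromen-4-one (no stereocentre) | O=c1c(-c2c(OCc3ccccc3)cc(OCc3ccccc3)c3c(=O)cc(-c4ccc(OCc5ccccc5)cc4)oc23)c(-c2ccc(OCc3ccccc3)c(OCc3ccccc3)c2)oc2cc(OCc3ccccc3)cc(OCc3ccccc3)c12 | intermediate
10 | 5,7-bis(benzyloxy)-2-[3,4-bis(benzyloxy)phenyl]-3-{(2R)-5,7-bis(benzyloxy)-2-[4-(benzyloxy)phenyl]-4-oxochroman-8-yl}-4H-chromen-4-one (not isolated) | O=C1C[C@H](c2ccc(OCc3ccccc3)cc2)Oc2c1c(OCc1ccccc1)cc(OCc1ccccc1)c2-c1c(-c2ccc(OCc3ccccc3)c(OCc3ccccc3)c2)oc2cc(OCc3ccccc3)cc(OCc3ccccc3)c2c1=O | intermediate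
11 | (2R,3R)-5,7-bis(benzyloxy)-2-[3,4-bis(benzyloxy)phenyl]-3-{(2R)-5,7-bis(benzyloxy)-2-[4-(benzyloxy)phenyl]-4-oxochroman-8-yl}chroman-4-one (2,3-cis) | O=C1C[C@H](c2ccc(OCc3ccccc3)cc2)Oc2c1c(OCc1ccccc1)cc(OCc1ccccc1)c2[C@H]1C(=O)c2c(OCc3ccccc3)cc(OCc3ccccc3)cc2O[C@H]1c1ccc(OCc2ccccc2)c(OCc2ccccc2)c1 | intermediate
12 | (2R,3R)-2-(3,4-dihydroxyphenyl)-5,7-dihydroxy-3-[(2R)-5,7-dihydroxy-2-(4-hydroxyphenyl)-4-oxochroman-8-yl]chroman-4-one (CNP0105436.4) | O=C1C[C@H](c2ccc(O)cc2)Oc2c1c(O)cc(O)c2[C@H]1C(=O)c2c(O)cc(O)cc2O[C@H]1c1ccc(O)c(O)c1 | target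

## Step count and risks

Total step count: 8. Longest linear sequence: 6 (steps 3, 4, 5, 6, 7, 8).

**Step 7 (key step, Proposed new method).**
- What may go wrong: hydrogen is not taken up by the tetrasubstituted C2=C3 bond of ring C, which ring D shields on both faces. Alternatively it is taken up with poor facial selectivity, because the catalyst's preference on trisubstituted flavones need not carry over to a 2,3-diaryl pyranone. Slow rotation about the C3–C8'' axis of 9 and 10 could add a matched and a mismatched rotamer.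
- Lesser processes are epimerisation at C3 by traces of alkoxide and over-reduction at C4. Over-reduction is reversible by a bicarbonate-buffered Dess–Martin oxidation, which leaves C3 alone.
- Fallback (known chemistry only; sets out from boronate 8, returns at 11): it avoids reducing a 2,3-diarylpyranone by adding ring B last as a nucleophile. Commercial 1-[2,4-bis(benzyloxy)-6-hydroxyphenyl]ethan-1-one is condensed with N,N-dimethylformamide dimethyl acetal to (E)-1-[2,4-bis(benzyloxy)-6-hydroxyphenyl]-3-(dimethylamino)prop-2-en-1-one F1. Iodine closes this to 5,7-bis(benzyloxy)-3-iodo-4H-chromen-4-one F2, the standard 3-iodochromone synthesis. Suzuki–Miyaura coupling of F2 with 8 (Pd(OAc)2, SPhos, K3PO4), now onto a chromone whose C2 is unsubstituted, gives 5,7-bis(benzyloxy)-3-{5,7-bis(benzyloxy)-2-[4-(benzyloxy)phenyl]-4-oxo-4H-chromen-8-yl}-4H-chromen-4-one F3. Copper-mediated 1,4-addition of 3,4-bis(benzyloxy)phenylmagnesium bromide (CuBr·SMe2, Me3SiCl, THF, −78 °C) to the C2–H chromone of F3 gives the silyl enol ether 5,7-bis(benzyloxy)-2-[3,4-bis(benzyloxy)phenyl]-3-{5,7-bis(benzyloxy)-2-[4-(benzyloxy)phenyl]-4-oxo-4H-chromen-8-yl}-4-(trimethylsilyloxy)-2H-chromene F4; the 2-aryl chromone of ring F is a far poorer acceptor. Fluoride-triggered protonation at −78 °C (Bu4NF, AcOH) places the proton on C3 anti to ring B and gives the racemic cis-chromanone (2R*,3R*)-5,7-bis(benzyloxy)-2-[3,4-bis(benzyloxy)phenyl]-3-{5,7-bis(benzyloxy)-2-[4-(benzyloxy)phenyl]-4-oxo-4H-chromen-8-yl}chroman-4-one F5. The known ruthenium–carbene hydrogenation of the one remaining 2-arylchromone (ring F, catalyst of step 7) then sets C2''. It gives 11 together with its diastereomer (2S,3S)-5,7-bis(benzyloxy)-2-[3,4-bis(benzyloxy)phenyl]-3-{(2R)-5,7-bis(benzyloxy)-2-[4-(benzyloxy)phenyl]-4-oxochroman-8-yl}chroman-4-one F6. The two are separated by chromatography and 11 goes on to step 8.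

**Step 6.**
- What may go wrong: slow transmetalation of the di-ortho-oxygenated boronate onto the hindered C3–palladium species, so that protodeboronation of 8 and reductive loss of iodine from 4 win.
- Fallback (sets out from 4 and 7, returns at 9, needs no boronate): the metal is moved to C3 and the transmetalation is changed from boron to tin and copper. Compound 4 is stannylated with (Me3Sn)2 and Pd(PPh3)4 to 5,7-bis(benzyloxy)-2-[3,4-bis(benzyloxy)phenyl]-3-(trimethylstannyl)-4H-chromen-4-one F7. F7 is joined to iodide 7 by a copper-assisted Stille coupling (Pd(PPh3)4, CuI, CsF, DMF, 45 °C) to give 9.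

**Step 2.**
- What may go wrong: incomplete or misdirected deprotonation, from poor solubility of 2 at −78 °C or competing metalation at the benzylic OCH2 groups, leading to mixtures.
- Fallback (sets out from 1, returns at 4): the iodine is introduced electrophilically on a deactivated substrate. Luteolin 1 is acetylated (Ac2O, pyridine) to 2-(3,4-diacetoxyphenyl)-4-oxo-4H-chromene-5,7-diyl diacetate F8. The acetoxy groups deactivate rings A and B, so that I2 with (NH4)2Ce(NO3)6 in MeCN should iodinate the enol-ether-like C3 and give 2-(3,4-diacetoxyphenyl)-3-iodo-4-oxo-4H-chromene-5,7-diyl diacetate F9. Exchange of the acetates for benzyl ethers (K2CO3, MeOH; then BnBr, DMF) gives 4.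

**Step 8.**
- What may go wrong: epimerisation at C3 on the palladium surface, or hydrogenolytic opening of the benzylic C2–O1 and C2''–O1'' bonds during the long exposure that the hindered 5- and 7''-benzyl ethers may need.
- Fallback (sets out from 11, returns at 12; it makes no new compound, F0): non-reductive debenzylation with BCl3 and pentamethylbenzene as cation scavenger in CH2Cl2 at −78 °C, quenched cold with MeOH. This is a Lewis-acid dealkylation, not a surface hydrogenolysis, and involves no hydrogen and no metal surface.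

## Further compounds

F1 | step 7 | (E)-1-[2,4-bis(benzyloxy)-6-hydroxyphenyl]-3-(dimethylamino)prop-2-en-1-one | CN(C)/C=C/C(=O)c1c(O)cc(OCc2ccccc2)cc1OCc1ccccc1
F2 | step 7 | 5,7-bis(benzyloxy)-3-iodo-4H-chromen-4-one | O=c1c(I)coc2cc(OCc3ccccc3)cc(OCc3ccccc3)c12
F3 | step 7 | 5,7-bis(benzyloxy)-3-{5,7-bis(benzyloxy)-2-[4-(benzyloxy)phenyl]-4-oxo-4H-chromen-8-yl}-4H-chromen-4-one | O=c1c(-c2c(OCc3ccccc3)cc(OCc3ccccc3)c3c(=O)cc(-c4ccc(OCc5ccccc5)cc4)oc23)coc2cc(OCc3ccccc3)cc(OCc3ccccc3)c12
F4 | step 7 | 5,7-bis(benzyloxy)-2-[3,4-bis(benzyloxy)phenyl]-3-{5,7-bis(benzyloxy)-2-[4-(benzyloxy)phenyl]-4-oxo-4H-chromen-8-yl}-4-(trimethylsilyloxy)-2H-chromene (racemic, not isolated) | C[Si](C)(C)OC1=C(c2c(OCc3ccccc3)cc(OCc3ccccc3)c3c(=O)cc(-c4ccc(OCc5ccccc5)cc4)oc23)C(c2ccc(OCc3ccccc3)c(OCc3ccccc3)c2)Oc2cc(OCc3ccccc3)cc(OCc3ccccc3)c12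
F5 | step 7 | (2R*,3R*)-5,7-bis(benzyloxy)-2-[3,4-bis(benzyloxy)phenyl]-3-{5,7-bis(benzyloxy)-2-[4-(benzyloxy)phenyl]-4-oxo-4H-chromen-8-yl}chroman-4-one (racemic cis; 2R,3R enantiomer drawn) | O=c1cc(-c2ccc(OCc3ccccc3)cc2)oc2c1c(OCc1ccccc1)cc(OCc1ccccc1)c2[C@H]1C(=O)c2c(OCc3ccccc3)cc(OCc3ccccc3)cc2O[C@H]1c1ccc(OCc2ccccc2)c(OCc2ccccc2)c1
F6 | step 7 | (2S,3S)-5,7-bis(benzyloxy)-2-[3,4-bis(benzyloxy)phenyl]-3-{(2R)-5,7-bis(benzyloxy)-2-[4-(benzyloxy)phenyl]-4-oxochroman-8-yl}chroman-4-one | O=C1C[C@H](c2ccc(OCc3ccccc3)cc2)Oc2c1c(OCc1ccccc1)cc(OCc1ccccc1)c2[C@@H]1C(=O)c2c(OCc3ccccc3)cc(OCc3ccccc3)cc2O[C@@H]1c1ccc(OCc2ccccc2)c(OCc2ccccc2)c1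
F7 | step 6 | 5,7-bis(benzyloxy)-2-[3,4-bis(benzyloxy)phenyl]-3-(trimethylstannyl)-4H-chromen-4-one | O=c1c([Sn](C)(C)C)c(-c2ccc(OCc3ccccc3)c(OCc3ccccc3)c2)oc2cc(OCc3ccccc3)cc(OCc3ccccc3)c12
F8 | step 2 | 2-(3,4-diacetoxyphenyl)-4-oxo-4H-chromene-5,7-diyl diacetate | CC(=O)Oc1ccc(-c2cc(=O)c3c(OC(C)=O)cc(OC(C)=O)cc3o2)cc1OC(C)=O
F9 | step 2 | 2-(3,4-diacetoxyphenyl)-3-iodo-4-oxo-4H-chromene-5,7-diyl diacetate | CC(=O)Oc1ccc(-c2oc3cc(OC(C)=O)cc(OC(C)=O)c3c(=O)c2I)cc1OC(C)=O
F0 | step 8 | none | none
A1 | alternative 1 | (2R)-5,7-bis(benzyloxy)-2-[3,4-bis(benzyloxy)phenyl]chroman-4-one | O=C1C[C@H](c2ccc(OCc3ccccc3)c(OCc3ccccc3)c2)Oc2cc(OCc3ccccc3)cc(OCc3ccccc3)c12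
A2 | alternative 1 | (2R)-5,7-bis(benzyloxy)-2-[4-(benzyloxy)phenyl]-8-bromochroman-4-one | O=C1C[C@H](c2ccc(OCc3ccccc3)cc2)Oc2c(Br)c(OCc3ccccc3)cc(OCc3ccccc3)c12
A3 | alternative 1 | (2R,3S)-5,7-bis(benzyloxy)-2-[3,4-bis(benzyloxy)phenyl]-3-{(2R)-5,7-bis(benzyloxy)-2-[4-(benzyloxy)phenyl]-4-oxochroman-8-yl}chroman-4-one (2,3-trans) | O=C1C[C@H](c2ccc(OCc3ccccc3)cc2)Oc2c1c(OCc1ccccc1)cc(OCc1ccccc1)c2[C@@H]1C(=O)c2c(OCc3ccccc3)cc(OCc3ccccc3)cc2O[C@H]1c1ccc(OCc2ccccc2)c(OCc2ccccc2)c1
A4 | alternative 2 | 1-[2,4-bis(benzyloxy)-6-hydroxyphenyl]-2-{5,7-bis(benzyloxy)-2-[4-(benzyloxy)phenyl]-4-oxo-4H-chromen-8-yl}ethan-1-one | O=C(Cc1c(OCc2ccccc2)cc(OCc2ccccc2)c2c(=O)cc(-c3ccc(OCc4ccccc4)cc3)oc12)c1c(O)cc(OCc2ccccc2)cc1OCc1ccccc1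
A5 | alternative 2 | 3,4-bis(benzyloxy)benzaldehyde | O=Cc1ccc(OCc2ccccc2)c(OCc2ccccc2)c1
A6 | alternative 2 | (2R*,3S*)-5,7-bis(benzyloxy)-2-[3,4-bis(benzyloxy)phenyl]-3-{5,7-bis(benzyloxy)-2-[4-(benzyloxy)phenyl]-4-oxo-4H-chromen-8-yl}chroman-4-one (racemic trans; 2R,3S enantiomer drawn) | O=c1cc(-c2ccc(OCc3ccccc3)cc2)oc2c1c(OCc1ccccc1)cc(OCc1ccccc1)c2[C@@H]1C(=O)c2c(OCc3ccccc3)cc(OCc3ccccc3)cc2O[C@H]1c1ccc(OCc2ccccc2)c(OCc2ccccc2)c1
A7 | alternative 3 | 5,7-bis(benzyloxy)-2-[4-(benzyloxy)phenyl]-8-(9-borabicyclo[3.3.1]nonan-9-yl)-4H-chromen-4-one | O=c1cc(-c2ccc(OCc3ccccc3)cc2)oc2c(B3C4CCCC3CCC4)c(OCc3ccccc3)cc(OCc3ccccc3)c12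
A8 | alternative 3 | 1-[2,4-bis(benzyloxy)-6-(methoxymethoxy)phenyl]-2-diazoethan-1-one | [N-]=[N+]=CC(=O)c1c(OCOC)cc(OCc2ccccc2)cc1OCc1ccccc1
A9 | alternative 3 | (2R,3S)-1-[2,4-bis(benzyloxy)-6-(methoxymethoxy)phenyl]-3-[3,4-bis(benzyloxy)phenyl]-2-{5,7-bis(benzyloxy)-2-[4-(benzyloxy)phenyl]-4-oxo-4H-chromen-8-yl}-3-hydroxypropan-1-one (anti aldol) | O[C@H](c1ccc(OCc2ccccc2)c(OCc2ccccc2)c1)[C@@H](c1c(OCc2ccccc2)cc(OCc2ccccc2)c2c(=O)cc(-c3ccc(OCc4ccccc4)cc3)oc12)C(=O)c1c(OCOC)cc(OCc2ccccc2)cc1OCc1ccccc1
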